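The route rests on disconnecting the C2–C3 bond of the chromane-2,4-dione: in its pyranone ring, quaternary C3 sits between lactone carbonyl C2 and ketone C4, a masked 2-formyl thioester. In one operation a Lewis acid opens a (2R,3R)-glycidic thioester at its fully substituted carbon and the thioester carbon shifts there with inversion, forming C2–C3, setting C3 and leaving the former α-carbon as the C4 aldehyde. The precursor is an S-ethyl oxirane-2-carbothioate, made by Sharpless epoxidation, whose C3 carries farnesyl and a 3-silyloxypropyl arm; a silyl ether is chosen because an acetal beside a polyene would itself start cationic cyclisation. Arylation, lactonisation and late diynyl addition complete the target.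

Key step: step 7

Abbreviations: farnesyl = (2E,6E)-3,7,11-trimethyldodeca-2,6,10-trien-1-yl; TBS = tert-butyldimethylsilyl.

Assumption 1: compounds 1, 2, 4, 11, 14, 21 and 24 are taken as catalogue chemicals.

Assumption 2: (S,S)-ProPhenol is taken to direct the diynyl group to the Re face of enal 23 (giving 5S); if the sense is the opposite, the (R,R)-ligand is used in the same step.

Remark: the carbinol centres formed in steps 8 and 18 are carried as epimer mixtures because both are oxidised later. The stereochemical bookkeeping is (2R,3R)-glycidic thioester 12 → (2S)-formyl thioester 13 → (3S)-dione.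

Step 1
Reactants: 1 (2E,6E)-farnesyl bromide; 2 ethyl propiolate
Product: 3 ethyl (5E,9E)-6,10,14-trimethylpentadeca-5,9,13-trien-2-ynoate
Conditions: CuI (10 mol %), K2CO3, n-Bu4NI (10 mol %), DMF, rt
Reagents that add atoms: none
Why: Copper-catalysed allylic substitution, in which the copper acetylide formed from 2 and CuI under mild carbonate base displaces the primary allylic bromide at its unhindered terminus, should give the skipped enynoate with both farnesyl alkenes unchanged.

Step 2
Reactants: 3 ethyl (5E,9E)-6,10,14-trimethylpentadeca-5,9,13-trien-2-ynoate; 4 (3-bromopropoxy)(tert-butyl)dimethylsilane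
Product: 7 ethyl (2Z,5E,9E)-3-{3-[(tert-butyldimethylsilyl)oxy]propyl}-6,10,14-trimethylpentadeca-2,5,9,13-tetraenoate, via Grignard reagent 5 (not isolated), via organocopper reagent 6 (not isolated)
Conditions: 4, Mg, THF, rt; CuBr·SMe2, THF, −40 °C; 3, −78 °C; sat. NH4Cl, −78 °C → rt
Reagents that add atoms: none
Why: syn-Carbocupration of the ynoate at −78 °C followed by cold protonation with retention places the new alkyl group cis to the vinyl hydrogen, so the ester should end cis to the farnesyl CH2 (2Z).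

Step 3
Reactants: 7 ethyl (2Z,5E,9E)-3-{3-[(tert-butyldimethylsilyl)oxy]propyl}-6,10,14-trimethylpentadeca-2,5,9,13-tetraenoate
Product: 8 (2Z,5E,9E)-3-{3-[(tert-butyldimethylsilyl)oxy]propyl}-6,10,14-trimethylpentadeca-2,5,9,13-tetraen-1-ol
Conditions: DIBAL-H (2.5 equiv), CH2Cl2, −78 °C; Rochelle salt work-up
Reagents that add atoms: none
Why: DIBAL-H 1,2-reduction of the conjugated ester should give the allylic alcohol without touching the alkene geometry, the isolated alkenes or the silyl ether.

Step 4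
Reactants: 8 (2Z,5E,9E)-3-{3-[(tert-butyldimethylsilyl)oxy]propyl}-6,10,14-trimethylpentadeca-2,5,9,13-tetraen-1-ol
Product: 9 [(2S,3R)-3-{3-[(tert-butyldimethylsilyl)oxy]propyl}-3-farnesyloxiran-2-yl]methanol
Conditions: Ti(OiPr)4 (10 mol %), diethyl L-(+)-tartrate (12 mol %), t-BuOOH, 4 Å MS, CH2Cl2, −20 °C
Reagents that add atoms: tert-butyl hydroperoxide, CC(C)(C)OO
Why: Sharpless asymmetric epoxidation epoxidises only the alkene bound through the allylic hydroxyl, and with the L-(+)-tartrate this (Z)-3,3-disubstituted allylic alcohol (a nerol-type substrate) should give the (2S,3R)-epoxide, the tartrate setting both epoxide carbons.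

Step 5
Reactants: 9 [(2S,3R)-3-{3-[(tert-butyldimethylsilyl)oxy]propyl}-3-farnesyloxiran-2-yl]methanol
Product: 10 (2R,3R)-3-{3-[(tert-butyldimethylsilyl)oxy]propyl}-3-farnesyloxirane-2-carboxylic acid
Conditions: TEMPO (0.2 equiv), PhI(OAc)2 (2.5 equiv), MeCN/pH 7 phosphate buffer, 0 °C → rt
Reagents that add atoms: water, O
Why: The TEMPO/PhI(OAc)2 oxidation takes the primary alcohol through the aldehyde hydrate to the acid under buffered conditions that should spare the epoxide, the trisubstituted alkenes and the silyl ether (the descriptor at C2 changes only by priority).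

Step 6
Reactants: 10 (2R,3R)-3-{3-[(tert-butyldimethylsilyl)oxy]propyl}-3-farnesyloxirane-2-carboxylic acid; 11 ethanethiol
Product: 12 S-ethyl (2R,3R)-3-{3-[(tert-butyldimethylsilyl)oxy]propyl}-3-farnesyloxirane-2-carbothioate
Conditions: DCC, DMAP (cat.), CH2Cl2, 0 °C
Reagents that add atoms: none
Why: Steglich thioesterification (carbodiimide activation with DMAP acyl transfer) at 0 °C should couple the freshly made glycidic acid with the thiol without the acid or heat that would decarboxylate it.

Step 7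
Reactants: 12 S-ethyl (2R,3R)-3-{3-[(tert-butyldimethylsilyl)oxy]propyl}-3-farnesyloxirane-2-carbothioate
Product: 13 S-ethyl (2S)-5-[(tert-butyldimethylsilyl)oxy]-2-formyl-2-farnesylpentanethioate
Conditions: BF3·OEt2 (1.0 equiv), 2,6-di-tert-butyl-4-methylpyridine (0.2 equiv), CH2Cl2, −78 → −20 °C; sat. NaHCO3
Reagents that add atoms: none
Why: BF3 binds the epoxide oxygen, the bond from oxygen to the fully substituted carbon ionises and, in the same event, the thioester carbonyl carbon moves from the α-carbon to that carbon on the face opposite the departing oxygen, while the α-carbon keeps the oxygen and becomes the aldehyde. The closest known reaction type is the Lewis-acid rearrangement of glycidic esters and glycidic thiol esters to 2-formyl (thio)esters by 1,2-acyl shift, a semipinacol-type epoxide rearrangement. No ring is closed. The quaternary centre is set by inversion at the migration terminus, so its (2S) configuration is dictated by the (3R) epoxide carbon installed in step 4. The step needs the acyl shift to win over hydride shift, proton loss and capture of the developing cation by an alkene or an oxygen. The high migratory aptitude of the thiol ester, the tertiary terminus, the low temperature, the hindered base that removes adventitious acid, and a side arm ending in a bulky, weakly basic silyl ether should secure this.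

Step 8
Reactants: 13 S-ethyl (2S)-5-[(tert-butyldimethylsilyl)oxy]-2-formyl-2-farnesylpentanethioate; 14 (2-bromophenoxy)(tert-butyl)dimethylsilane
Product: 16 S-ethyl (2S)-5-[(tert-butyldimethylsilyl)oxy]-2-[hydroxy(2-{[tert-butyldimethylsilyl]oxy}phenyl)methyl]-2-farnesylpentanethioate (carbinol epimers), via aryl Grignard reagent 15 (not isolated)
Conditions: 14, Mg, THF, rt; 13, THF, −78 → −40 °C; sat. NH4Cl at −40 °C
Reagents that add atoms: none
Why: Chemoselective Grignard 1,2-addition should occur at the aldehyde, which is far more electrophilic than the thioester on the same quaternary carbon, and neither carbonyl is enolisable, so cold addition and cold quench should stop at the secondary alcohol.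

Step 9
Reactants: 16 S-ethyl (2S)-5-[(tert-butyldimethylsilyl)oxy]-2-[hydroxy(2-{[tert-butyldimethylsilyl]oxy}phenyl)methyl]-2-farnesylpentanethioate
Product: 17 S-ethyl (2S)-5-hydroxy-2-[hydroxy(2-{[tert-butyldimethylsilyl]oxy}phenyl)methyl]-2-farnesylpentanethioate
Conditions: CSA (0.1 equiv), MeOH/CH2Cl2, 0 °C
Reagents that add atoms: none
Why: Acid-catalysed methanolysis cleaves a primary alkyl TBS ether much faster than a phenolic TBS ether, which is stable to acid, so selective silyl ether solvolysis should free only the side-arm hydroxyl and leave the thioester intact.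

Step 10
Reactants: 17 S-ethyl (2S)-5-hydroxy-2-[hydroxy(2-{[tert-butyldimethylsilyl]oxy}phenyl)methyl]-2-farnesylpentanethioate
Product: 18 S-ethyl (2S)-2-(2-{[tert-butyldimethylsilyl]oxy}benzoyl)-5-oxo-2-farnesylpentanethioate
Conditions: (COCl)2, DMSO, CH2Cl2, −78 °C; Et3N, −78 → 0 °C
Reagents that add atoms: none
Why: Swern oxidation turns both hydroxyls into alkoxysulfonium ions before base is added, so the 1,5-diol should go to the keto aldehyde without passing through a lactol that other oxidants would take on to a lactone, and the quaternary centre cannot epimerise.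

Step 11
Reactants: 18 S-ethyl (2S)-2-(2-{[tert-butyldimethylsilyl]oxy}benzoyl)-5-oxo-2-farnesylpentanethioate
Product: 20 3-[(3S)-2,4-dioxo-3-farnesyl-3,4-dihydro-2H-chromen-3-yl]propanal, via phenol 19 (not isolated)
Conditions: TBAF/AcOH (1:1, 1.2 equiv), THF, 0 °C; then AgOCOCF3 (3 equiv), Na2HPO4, MeCN, rt, dark
Reagents that add atoms: none
Why: Buffered fluoride cleaves the labile ortho-acyl aryl silyl ether, and silver trifluoroacetate then activates the thioester and binds the thiolate as AgSEt, so the phenol should acylate irreversibly by 6-exo-trig closure (silver-assisted thioester-to-ester acyl transfer) under conditions that spare the aldehyde.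

Step 12
Reactants: 21 dec-2-yn-1-ol
Product: 22 (2Z)-dec-2-en-1-ol
Conditions: H2 (1 atm), Pd/CaCO3 poisoned with Pb(OAc)2, quinoline, EtOAc, rt
Reagents that add atoms: none
Why: Semihydrogenation over lead-poisoned palladium adds hydrogen syn and should stop at the cis-alkene.

Step 13
Reactants: 22 (2Z)-dec-2-en-1-ol
Product: 23 (2Z)-dec-2-enal
Conditions: Dess–Martin periodinane, NaHCO3, CH2Cl2, 0 °C; used at once
Reagents that add atoms: none
Why: Buffered Dess–Martin oxidation at 0 °C should give the (Z)-enal without the acid or base that would isomerise it to the (E)-isomer.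

Step 14
Reactants: 24 1,4-bis(trimethylsilyl)buta-1,3-diyne
Product: 26 buta-1,3-diyn-1-yl(trimethyl)silane, via lithium acetylide 25 (not isolated)
Conditions: MeLi·LiBr (1.0 equiv), Et2O, 0 °C → rt; sat. NH4Cl; used as a toluene solution
Reagents that add atoms: none
Why: Mono-protodesilylation, in which methyllithium attacks one silicon and the resulting acetylide anion deactivates the second silyl group toward cleavage, should give the terminal diyne after protonation.

Step 15
Reactants: 23 (2Z)-dec-2-enal; 26 buta-1,3-diyn-1-yl(trimethyl)silane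
Product: 28 (5S,6Z)-1-(trimethylsilyl)tetradec-6-ene-1,3-diyn-5-ol, via zinc acetylide 27 (not isolated)
Conditions: (S,S)-ProPhenol (20 mol %), Me2Zn (3 equiv), Ph3P=O (40 mol %), toluene, 0–4 °C
Reagents that add atoms: none
Why: Catalytic asymmetric alkynylation, in which the dinuclear zinc–ProPhenol complex binds the aldehyde and the zinc acetylide and delivers the diynyl group by 1,2-addition to one enal face, should set the carbinol centre (5S) under ligand control.

Step 16
Reactants: 28 (5S,6Z)-1-(trimethylsilyl)tetradec-6-ene-1,3-diyn-5-ol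
Product: 29 tert-butyl(dimethyl){[(5S,6Z)-1-(trimethylsilyl)tetradec-6-ene-1,3-diyn-5-yl]oxy}silane
Conditions: TBSCl, imidazole, CH2Cl2, 0 °C → rt
Reagents that add atoms: tert-butyldimethylsilyl chloride, CC(C)(C)[Si](C)(C)Cl
Why: O-Silylation of the secondary alcohol under imidazole catalysis should protect the carbinol for the chromium and oxidation steps, while the C-silyl group on the diyne is inert to imidazole.

Step 17
Reactants: 29 tert-butyl(dimethyl){[(5S,6Z)-1-(trimethylsilyl)tetradec-6-ene-1,3-diyn-5-yl]oxy}silane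
Product: 30 tert-butyl{[(5S,6Z)-1-iodotetradec-6-ene-1,3-diyn-5-yl]oxy}dimethylsilane
Conditions: N-iodosuccinimide (1.2 equiv), AgNO3 (0.1 equiv), DMF, rt, dark
Reagents that add atoms: N-iodosuccinimide, O=C1CCC(=O)N1I
Why: Silver-catalysed ipso-iododesilylation, in which a silver acetylide formed from the alkynylsilane is iodinated by N-iodosuccinimide, should give the 1-iodoalkyne directly and leave the silyl ether alone.

Step 18
Reactants: 20 3-[(3S)-2,4-dioxo-3-farnesyl-3,4-dihydro-2H-chromen-3-yl]propanal; 30 tert-butyl{[(5S,6Z)-1-iodotetradec-6-ene-1,3-diyn-5-yl]oxy}dimethylsilane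
Product: 32 (3S)-3-[(8S,9Z)-8-[(tert-butyldimethylsilyl)oxy]-3-hydroxyheptadec-9-ene-4,6-diyn-1-yl]-3-farnesyl-2H-chromene-2,4(3H)-dione (C3′ epimers), via alkynylchromium reagent 31 (not isolated)
Conditions: CrCl2 (4 equiv), THF/DMF, 0 °C → rt; water; crude product carried on at once
Reagents that add atoms: none
Why: In this Nozaki–Hiyama–Kishi-type addition CrCl2 inserts into the alkynyl C–I bond and the alkynylchromium should add only to the aldehyde, leaving the hindered C4 ketone and the lactone alone, while the covalent chromium alkoxide is a poor nucleophile toward the aryl lactone.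

Step 19
Reactants: 32 (3S)-3-[(8S,9Z)-8-[(tert-butyldimethylsilyl)oxy]-3-hydroxyheptadec-9-ene-4,6-diyn-1-yl]-3-farnesyl-2H-chromene-2,4(3H)-dione
Product: 33 (3S)-3-[(8S,9Z)-8-[(tert-butyldimethylsilyl)oxy]-3-oxoheptadec-9-ene-4,6-diyn-1-yl]-3-farnesyl-2H-chromene-2,4(3H)-dione
Conditions: Dess–Martin periodinane, NaHCO3, CH2Cl2, 0 °C
Reagents that add atoms: none
Why: Dess–Martin oxidation of the crude propargylic alcohol under buffered, non-nucleophilic conditions should give the ynone before the δ-hydroxyl can transacylate the aryl lactone.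

Step 20
Reactants: 33 (3S)-3-[(8S,9Z)-8-[(tert-butyldimethylsilyl)oxy]-3-oxoheptadec-9-ene-4,6-diyn-1-yl]-3-farnesyl-2H-chromene-2,4(3H)-dione
Product: 34 (3S)-3-[(8S,9Z)-8-hydroxy-3-oxoheptadec-9-ene-4,6-diyn-1-yl]-3-farnesyl-2H-chromene-2,4(3H)-dione (CNP0346147.1)
Conditions: 48% HF (aq.), MeCN, 0 °C
Reagents that add atoms: none
Why: Acidic fluoride desilylation should remove the secondary TBS ether without any base or strong nucleophile, which neither the diynone nor the dione would tolerate, and it touches no stereocentre.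

Compound list
1 | (2E,6E)-farnesyl bromide | BrC/C=C(\C)CC/C=C(\C)CCC=C(C)C | starting material
2 | ethyl propiolate | CCOC(=O)C#C | starting material
3 | ethyl (5E,9E)-6,10,14-trimethylpentadeca-5,9,13-trien-2-ynoate | CCOC(=O)C#CC/C=C(\C)CC/C=C(\C)CCC=C(C)C | intermediate
4 | (3-bromopropoxy)(tert-butyl)dimethylsilane | CC(C)(C)[Si](C)(C)OCCCBr | starting material
5 | {3-[(tert-butyldimethylsilyl)oxy]propyl}magnesium bromide | CC(C)(C)[Si](C)(C)OCCC[Mg]Br | intermediate (not isolated)
6 | {3-[(tert-butyldimethylsilyl)oxy]propyl}copper, as its MgBr2 complex | CC(C)(C)[Si](C)(C)OCCC[Cu] | intermediate (not isolated)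
7 | ethyl (2Z,5E,9E)-3-{3-[(tert-butyldimethylsilyl)oxy]propyl}-6,10,14-trimethylpentadeca-2,5,9,13-tetraenoate | CCOC(=O)/C=C(/CCCO[Si](C)(C)C(C)(C)C)C/C=C(\C)CC/C=C(\C)CCC=C(C)C | intermediate
8 | (2Z,5E,9E)-3-{3-[(tert-butyldimethylsilyl)oxy]propyl}-6,10,14-trimethylpentadeca-2,5,9,13-tetraen-1-ol | OC/C=C(/CCCO[Si](C)(C)C(C)(C)C)C/C=C(\C)CC/C=C(\C)CCC=C(C)C | intermediate
9 | [(2S,3R)-3-{3-[(tert-butyldimethylsilyl)oxy]propyl}-3-farnesyloxiran-2-yl]methanol | CC(C)(C)[Si](C)(C)OCCC[C@@](O1)(C/C=C(\C)CC/C=C(\C)CCC=C(C)C)[C@@H]1CO | intermediate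
10 | (2R,3R)-3-{3-[(tert-butyldimethylsilyl)oxy]propyl}-3-farnesyloxirane-2-carboxylic acid | CC(C)(C)[Si](C)(C)OCCC[C@@](O1)(C/C=C(\C)CC/C=C(\C)CCC=C(C)C)[C@@H]1C(=O)O | intermediate
11 | ethanethiol | CCS | starting material
12 | S-ethyl (2R,3R)-3-{3-[(tert-butyldimethylsilyl)oxy]propyl}-3-farnesyloxirane-2-carbothioate | CC(C)(C)[Si](C)(C)OCCC[C@@](O1)(C/C=C(\C)CC/C=C(\C)CCC=C(C)C)[C@@H]1C(=O)SCC | intermediate
13 | S-ethyl (2S)-5-[(tert-butyldimethylsilyl)oxy]-2-formyl-2-farnesylpentanethioate | CC(C)(C)[Si](C)(C)OCCC[C@@](C=O)(C/C=C(\C)CC/C=C(\C)CCC=C(C)C)C(=O)SCC | intermediate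
14 | (2-bromophenoxy)(tert-butyl)dimethylsilane | CC(C)(C)[Si](C)(C)Oc1ccccc1Br | starting material
15 | {2-[(tert-butyldimethylsilyl)oxy]phenyl}magnesium bromide | CC(C)(C)[Si](C)(C)Oc1ccccc1[Mg]Br | intermediate (not isolated)
16 | S-ethyl (2S)-5-[(tert-butyldimethylsilyl)oxy]-2-[hydroxy(2-{[tert-butyldimethylsilyl]oxy}phenyl)methyl]-2-farnesylpentanethioate, carbinol epimers | CC(C)(C)[Si](C)(C)OCCC[C@@](C(O)c1ccccc1O[Si](C)(C)C(C)(C)C)(C/C=C(\C)CC/C=C(\C)CCC=C(C)C)C(=O)SCC | intermediate
17 | S-ethyl (2S)-5-hydroxy-2-[hydroxy(2-{[tert-butyldimethylsilyl]oxy}phenyl)methyl]-2-farnesylpentanethioate, carbinol epimers | OCCC[C@@](C(O)c1ccccc1O[Si](C)(C)C(C)(C)C)(C/C=C(\C)CC/C=C(\C)CCC=C(C)C)C(=O)SCC | intermediate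
18 | S-ethyl (2S)-2-(2-{[tert-butyldimethylsilyl]oxy}benzoyl)-5-oxo-2-farnesylpentanethioate | O=CCC[C@@](C(=O)c1ccccc1O[Si](C)(C)C(C)(C)C)(C/C=C(\C)CC/C=C(\C)CCC=C(C)C)C(=O)SCC | intermediate
19 | S-ethyl (2S)-2-(2-hydroxybenzoyl)-5-oxo-2-farnesylpentanethioate | O=CCC[C@@](C(=O)c1ccccc1O)(C/C=C(\C)CC/C=C(\C)CCC=C(C)C)C(=O)SCC | intermediate (not isolated)
20 | 3-[(3S)-2,4-dioxo-3-farnesyl-3,4-dihydro-2H-chromen-3-yl]propanal | O=CCC[C@@]1(C/C=C(\C)CC/C=C(\C)CCC=C(C)C)C(=O)Oc2ccccc2C1=O | intermediate
21 | dec-2-yn-1-ol | CCCCCCCC#CCO | starting material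
22 | (2Z)-dec-2-en-1-ol | CCCCCCC/C=C\CO | intermediate
23 | (2Z)-dec-2-enal | CCCCCCC/C=C\C=O | intermediate
24 | 1,4-bis(trimethylsilyl)buta-1,3-diyne | C[Si](C)(C)C#CC#C[Si](C)(C)C | starting material
25 | lithium 4-(trimethylsilyl)buta-1,3-diyn-1-ide | [Li]C#CC#C[Si](C)(C)C | intermediate (not isolated)
26 | buta-1,3-diyn-1-yl(trimethyl)silane | C#CC#C[Si](C)(C)C | intermediate
27 | methyl[4-(trimethylsilyl)buta-1,3-diyn-1-yl]zinc | C[Zn]C#CC#C[Si](C)(C)C | intermediate (not isolated)
28 | (5S,6Z)-1-(trimethylsilyl)tetradec-6-ene-1,3-diyn-5-ol | CCCCCCC/C=C\[C@H](O)C#CC#C[Si](C)(C)C | intermediate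
29 | tert-butyl(dimethyl){[(5S,6Z)-1-(trimethylsilyl)tetradec-6-ene-1,3-diyn-5-yl]oxy}silane | CCCCCCC/C=C\[C@H](O[Si](C)(C)C(C)(C)C)C#CC#C[Si](C)(C)C | intermediate
30 | tert-butyl{[(5S,6Z)-1-iodotetradec-6-ene-1,3-diyn-5-yl]oxy}dimethylsilane | CCCCCCC/C=C\[C@H](O[Si](C)(C)C(C)(C)C)C#CC#CI | intermediate
31 | dichloro{(5S,6Z)-5-[(tert-butyldimethylsilyl)oxy]tetradec-6-ene-1,3-diyn-1-yl}chromium | CCCCCCC/C=C\[C@H](O[Si](C)(C)C(C)(C)C)C#CC#C[Cr](Cl)Cl | intermediate (not isolated)
32 | (3S)-3-[(8S,9Z)-8-[(tert-butyldimethylsilyl)oxy]-3-hydroxyheptadec-9-ene-4,6-diyn-1-yl]-3-farnesyl-2H-chromene-2,4(3H)-dione, C3′ epimers | CCCCCCC/C=C\[C@H](O[Si](C)(C)C(C)(C)C)C#CC#CC(O)CC[C@@]1(C/C=C(\C)CC/C=C(\C)CCC=C(C)C)C(=O)Oc2ccccc2C1=O | intermediate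
33 | (3S)-3-[(8S,9Z)-8-[(tert-butyldimethylsilyl)oxy]-3-oxoheptadec-9-ene-4,6-diyn-1-yl]-3-farnesyl-2H-chromene-2,4(3H)-dione | CCCCCCC/C=C\[C@H](O[Si](C)(C)C(C)(C)C)C#CC#CC(=O)CC[C@@]1(C/C=C(\C)CC/C=C(\C)CCC=C(C)C)C(=O)Oc2ccccc2C1=O | intermediate
34 | (3S)-3-[(8S,9Z)-8-hydroxy-3-oxoheptadec-9-ene-4,6-diyn-1-yl]-3-farnesyl-2H-chromene-2,4(3H)-dione | CCCCCCC/C=C\[C@H](O)C#CC#CC(=O)CC[C@@]1(C/C=C(\C)CC/C=C(\C)CCC=C(C)C)C(=O)Oc2ccccc2C1=O | target

Total step count: 20.
Longest linear sequence: 14 steps (steps 1–11, then 18–20).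

Steps most likely to fail

Step 7. The acyl shift may lose to hydride shift (giving a 2-oxo thioester) or to proton loss (giving an allylic alcohol). The developing cation may also be captured by the silyl ether oxygen or a farnesyl alkene. Ionisation to a free cation would erode the transfer of configuration. The fallback sets out from epoxy alcohol 9 and comes back at aldehyde 20. Compound 9 is silylated (TBSOTf, 2,6-lutidine) to the bis-silyl ether F1. Methylaluminium bis(4-bromo-2,6-di-tert-butylphenoxide) in CH2Cl2 at −78 °C then opens the epoxide at the tertiary carbon, and the silyloxymethyl group, in place of an acyl group, shifts there with inversion (the organoaluminium-promoted epoxy silyl ether rearrangement) to give the quaternary β-silyloxy aldehyde F2. Grignard reagent 15 adds to give the carbinol F3, CSA in MeOH removes both alkyl silyl groups to give the triol F4, and Swern oxidation gives the keto dialdehyde F5. TBAF/AcOH then frees the phenol, which closes onto the neighbouring formyl group as the lactol F6, and Dess–Martin oxidation of the lactol gives 20.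

Step 18. The δ-oxygen of the new propargylic alkoxide or alcohol may transacylate the activated aryl lactone, opening the dione ring, and insertion of divalent chromium into the diynyl iodide may be slow or lead to homocoupling. The fallback sets out from thioester 18 (with iodide 30) and comes back at 33, closing the lactone last so that no hydroxyl ever faces the aryl lactone. CrCl2-mediated addition of 30 to 18 gives the carbinol F7, in which a δ-hydroxyl next to an S-alkyl thioester is harmless. Dess–Martin oxidation gives the diynone F8. TBAF/AcOH at 0 °C frees the phenol F9, and AgOCOCF3/Na2HPO4 closes the lactone while the thiolate is held as AgSEt and cannot add to the diynone, giving 33.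

Step 15. The (Z)-enal may isomerise to the (E)-enal under the zinc alkoxide conditions, and facial selectivity on a cis-enal may be insufficient. The fallback sets out from enal 23 and lithium acetylide 25 and comes back at 28. Acetylide 25 is added to 23 at −78 °C, where the cis-alkene is safe, to give the racemic carbinol F10. Dess–Martin oxidation gives the enynone F11. Midland reduction with (S)-Alpine-Borane (B-isopinocampheyl-9-borabicyclo[3.3.1]nonane from (−)-α-pinene), in which the rod-like diynyl group acts as the small substituent, should give 28.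

Further compounds
F1 | step 7 | tert-butyl({(2S,3R)-3-{3-[(tert-butyldimethylsilyl)oxy]propyl}-3-farnesyloxiran-2-yl}methoxy)dimethylsilane | CC(C)(C)[Si](C)(C)OCCC[C@@](O1)(C/C=C(\C)CC/C=C(\C)CCC=C(C)C)[C@@H]1CO[Si](C)(C)C(C)(C)C
F2 | step 7 | (2R)-5-[(tert-butyldimethylsilyl)oxy]-2-{[(tert-butyldimethylsilyl)oxy]methyl}-2-farnesylpentanal | CC(C)(C)[Si](C)(C)OCCC[C@@](C=O)(C/C=C(\C)CC/C=C(\C)CCC=C(C)C)CO[Si](C)(C)C(C)(C)C
F3 | step 7 | (2R)-5-[(tert-butyldimethylsilyl)oxy]-2-{[(tert-butyldimethylsilyl)oxy]methyl}-1-(2-{[tert-butyldimethylsilyl]oxy}phenyl)-2-farnesylpentan-1-ol, carbinol epimers | CC(C)(C)[Si](C)(C)OCCC[C@@](C(O)c1ccccc1O[Si](C)(C)C(C)(C)C)(C/C=C(\C)CC/C=C(\C)CCC=C(C)C)CO[Si](C)(C)C(C)(C)C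
F4 | step 7 | (2R)-2-(hydroxymethyl)-1-(2-{[tert-butyldimethylsilyl]oxy}phenyl)-2-farnesylpentane-1,5-diol, carbinol epimers | OCCC[C@@](C(O)c1ccccc1O[Si](C)(C)C(C)(C)C)(C/C=C(\C)CC/C=C(\C)CCC=C(C)C)CO
F5 | step 7 | (4R)-4-formyl-5-oxo-5-(2-{[tert-butyldimethylsilyl]oxy}phenyl)-4-farnesylpentanal | O=CCC[C@@](C(=O)c1ccccc1O[Si](C)(C)C(C)(C)C)(C/C=C(\C)CC/C=C(\C)CCC=C(C)C)C=O
F6 | step 7 | 3-[(3R)-2-hydroxy-4-oxo-3-farnesyl-3,4-dihydro-2H-chromen-3-yl]propanal, lactol epimers | O=CCC[C@@]1(C/C=C(\C)CC/C=C(\C)CCC=C(C)C)C(O)Oc2ccccc2C1=O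
F7 | step 18 | S-ethyl (2S,10S,11Z)-2-(2-{[tert-butyldimethylsilyl]oxy}benzoyl)-10-[(tert-butyldimethylsilyl)oxy]-5-hydroxy-2-farnesylnonadec-11-ene-6,8-diynethioate, C5 epimers | CCCCCCC/C=C\[C@H](O[Si](C)(C)C(C)(C)C)C#CC#CC(O)CC[C@@](C(=O)c1ccccc1O[Si](C)(C)C(C)(C)C)(C/C=C(\C)CC/C=C(\C)CCC=C(C)C)C(=O)SCC
F8 | step 18 | S-ethyl (2S,10S,11Z)-2-(2-{[tert-butyldimethylsilyl]oxy}benzoyl)-10-[(tert-butyldimethylsilyl)oxy]-5-oxo-2-farnesylnonadec-11-ene-6,8-diynethioate | CCCCCCC/C=C\[C@H](O[Si](C)(C)C(C)(C)C)C#CC#CC(=O)CC[C@@](C(=O)c1ccccc1O[Si](C)(C)C(C)(C)C)(C/C=C(\C)CC/C=C(\C)CCC=C(C)C)C(=O)SCC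
F9 | step 18 | S-ethyl (2S,10S,11Z)-10-[(tert-butyldimethylsilyl)oxy]-2-(2-hydroxybenzoyl)-5-oxo-2-farnesylnonadec-11-ene-6,8-diynethioate | CCCCCCC/C=C\[C@H](O[Si](C)(C)C(C)(C)C)C#CC#CC(=O)CC[C@@](C(=O)c1ccccc1O)(C/C=C(\C)CC/C=C(\C)CCC=C(C)C)C(=O)SCC
F10 | step 15 | (6Z)-1-(trimethylsilyl)tetradec-6-ene-1,3-diyn-5-ol, racemic | CCCCCCC/C=C\C(O)C#CC#C[Si](C)(C)C
F11 | step 15 | (6Z)-1-(trimethylsilyl)tetradec-6-ene-1,3-diyn-5-one | CCCCCCC/C=C\C(=O)C#CC#C[Si](C)(C)C
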